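**Assumption (numbering and supply):** the furan carbons are C1–C4 (chain on C3) and the chain runs C5 to the lactone carbonyl C19, with methyls on C8, C12 and C16. The target is then (7E,10S,11E,15R,16S). Geranyl benzoate, 3-bromofuran, oxetane, isopropenylboronic acid pinacol ester, (−)-sparteine and the D-fructose-derived Shi ketone are taken as commercial.

## Structural features

The target is a linear C22 furanoterpenoid: a 3-alkylfuran (C1–C4), a C5–C19 chain and an acetate on C10. The chain carries two E-trisubstituted alkenes, C7=C8 and C11=C12, on either side of the acetoxy carbon C10 (S). C7=C8–C9–C10(OAc)–C11=C12 is therefore a 3-acyloxy-1,5-diene. At the other end, C15 (R, secondary OH) stands next to the quaternary C16 (S), which bears a methyl and the ring oxygen of a γ-lactone (C16–C19). The C15/C16 relationship is the one that results from anti addition of two oxygens across an (E)-C15=C16 alkene. Syn-dihydroxylation of that E-alkene followed by lactonisation would give the wrong diastereomer, so an epoxide opened with inversion at C16 is needed. C10 is five bonds from C15, so no relay between the two stereochemical regions is realistic. Fragile groups are the furan (acid, electrophilic oxidants), the allylic acetate (ionisation, Pd(0)), the lactone (bases, nucleophiles) and the skipped diene (isomerisation of any C10 carbonyl precursor). The real difficulty is the isolated C10 stereocentre, which must be set together with the geometry of a flanking trisubstituted alkene and a fragment union, under conditions that tolerate the oxygenated C15–C19 terminus.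

## Logic of the disconnections

**24 ⇒ 22.** The C16–O(lactone) bond and the O–tert-butyl bond are cut. The lactone is closed last by opening the C15/C16 epoxide with the ester carbonyl. This gives the required anti C15/C16 relationship stereospecifically and keeps the C15 hydroxyl masked as the epoxide through the whole route, so no protecting group is needed. The demand is 5-exo attack at the tertiary C16 with clean inversion under acid mild enough for the furan and the allylic acetate.

**22 ⇒ 21.** The acetyl C–O bond is cut. This is a plain acylation of the only free hydroxyl.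

**21 ⇒ 18 + 9 (key).** The C9–C10 bond is cut with allylic transposition, so that the C7=C8 alkene becomes a C8=C9 methylidene and C7 becomes a boron-bearing stereocentre. The 3-oxy-1,5-diene is the retron of an α-substituted allylboron addition to an enal. One step then forms C9–C10, sets C10, fixes the C7=C8 geometry and joins the furan half to the oxygenated half. The precursor stereocentre (C7–B) is far easier to make than C10 itself. The demand is high E selectivity and complete chirality transfer under neutral conditions.

**9 ⇒ 8 ⇒ 7.** Only the oxidation state and protection at C10 change. The allylic benzoate is needed in 7 to deactivate C11=C12 during the epoxidation and is then converted to the enal.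

**7 ⇒ 6.** The two C–O bonds of the epoxide are cut, leaving the (E)-C15=C16 alkene. A catalyst-controlled epoxidation sets both C15 and C16 in one event. The demand is site selectivity over C11=C12.

**6 ⇒ 3 + 4, and 3 ⇒ 2 ⇒ 1.** The C17–C18 bond is cut, giving an allylic bromide and an acetate enolate. The bromide goes back, by way of the allylic alcohol, to 1. Both the C11=C12 and the C15=C16 geometries are bought with 1. The demand is selective oxidation of the E-methyl of the terminal alkene of 1.

**18 ⇒ 14 + 15, and 14 ⇒ 13 ⇒ 10 + 11.** The C7–C8 bond is cut with a 1,2-metallate retron, which gives a primary carbamate and an alkenyl boronate. The C7 stereocentre then comes from an enantioselective deprotonation. The carbamate goes back to the alcohol, and the C4–C5 bond of the alcohol is cut to a 3-furyl anion and a three-carbon electrophile.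

## Other disconnections considered

**Alternative 1:** This is the first disconnection that comes to mind. The C10–C11 bond is cut to the (E)-vinyl iodide A1 and the β,γ-unsaturated aldehyde A2, joined by a Nozaki–Hiyama–Kishi coupling under a chiral ligand. The chosen plan is preferred for four reasons. A2 conjugates readily to the α,β-unsaturated isomer. Addition of a 2,2-disubstituted alkenylchromium to an unbranched aldehyde is only under reagent control, which is usually modest. The C7=C8 geometry needs its own olefination and A1 its own carbometalation sequence. The step sets only C10, whereas the step 18 + 9 → 21 sets C10 and the alkene geometry while joining the halves.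

**Alternative 2:** The C9–C10 bond is cut through the bis-allyl ether A3, which has an (R)-configured C7–O stereocentre. The forward step is a [2,3]-Wittig rearrangement with n-BuLi and has the same topology as the chosen step. It needs an organolithium base, which the tert-butyl ester (and any lactone) would not survive, so the C15–C19 end would have to be carried in masked form at the cost of several steps. Its E/Z outcome for 2-methylallyl ethers also depends strongly on the carbanion substituent. The allylboration is the neutral counterpart and is run directly on 9.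

**Alternative 3:** The C15–C16 bond is cut to the aldehyde A4 and the silyloxyfuran A5. A late vinylogous Mukaiyama aldol would give the butenolide A6, followed by conjugate reduction. Two new stereocentres, one quaternary, would have to be set by the catalyst alone on an unbranched aliphatic aldehyde. The required relative configuration is not assured by any transition-state argument. A4 still contains the unsolved C10 problem. A chemoselective 1,4-reduction beside two trisubstituted alkenes and a furan is added. The epoxide route 6 → 7 → 24 fixes the same two centres by a stereospecific sequence.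

Key step: step 10

## Route

Step 1
Reactants: 1 geranyl benzoate [(2E)-3,7-dimethylocta-2,6-dien-1-yl benzoate]
Product: 2 (2E,6E)-8-hydroxy-3,7-dimethylocta-2,6-dien-1-yl benzoate
Conditions: SeO2 (0.1 equiv), t-BuOOH (70% aq.), salicylic acid (cat.), CH2Cl2, rt
Reagents that add atoms: tert-butyl hydroperoxide, CC(C)(C)OO (source of the new oxygen, relayed through selenium dioxide, O=[Se]=O)
Why: Catalytic SeO2 allylic oxidation (ene reaction, then [2,3]-shift of the allylseleninic acid) attacks the E-methyl of the terminal trisubstituted alkene; the C11=C12 alkene is deactivated by the allylic benzoate, and both alkene geometries are kept.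

Step 2
Reactants: 2 (2E,6E)-8-hydroxy-3,7-dimethylocta-2,6-dien-1-yl benzoate
Product: 3 (2E,6E)-8-bromo-3,7-dimethylocta-2,6-dien-1-yl benzoate
Conditions: CBr4, PPh3, CH2Cl2, 0 °C
Reagents that add atoms: carbon tetrabromide, BrC(Br)(Br)Br
Why: Appel bromination; SN2 displacement of the oxyphosphonium at the primary allylic carbon leaves the benzoate and the alkene geometry untouched.

Step 3
Reactants: 3 (2E,6E)-8-bromo-3,7-dimethylocta-2,6-dien-1-yl benzoate; 4 tert-butyl acetate
Product: 6 tert-butyl (4E,8E)-10-(benzoyloxy)-4,8-dimethyldeca-4,8-dienoate, via lithium enolate of tert-butyl acetate 5 (not isolated)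
Conditions: LDA, THF, −78 °C; then 3, DMPU, −78 → −40 °C
Reagents that add atoms: none
Why: Ester enolate alkylation (SN2) of a primary allylic bromide adds C18–C19; the benzoate has no α-hydrogen and should be attacked only slowly at low temperature, which is why it is used in place of the acetate.

Step 4
Reactants: 6 tert-butyl (4E,8E)-10-(benzoyloxy)-4,8-dimethyldeca-4,8-dienoate
Product: 7 tert-butyl 3-[(2R,3R)-3-[(3E)-5-(benzoyloxy)-3-methylpent-3-en-1-yl]-2-methyloxiran-2-yl]propanoate
Conditions: D-fructose-derived Shi ketone (0.3 equiv), Oxone, K2CO3, Bu4NHSO4 (cat.), MeCN–DMM/aq. borate buffer (pH ≈ 10.5), 0 °C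
Reagents that add atoms: Oxone (potassium peroxymonosulfate), [K+].[O-]S(=O)(=O)OO
Why: Shi asymmetric epoxidation (chiral dioxirane, spiro transition state) of the E-trisubstituted C15=C16 alkene; the known facial preference of the D-fructose-derived ketone for E- and trisubstituted alkenes should give the (15R,16R) epoxide. The C11=C12 alkene is electron-poor because of the allylic benzoate and should be spared.

Step 5
Reactants: 7 tert-butyl 3-[(2R,3R)-3-[(3E)-5-(benzoyloxy)-3-methylpent-3-en-1-yl]-2-methyloxiran-2-yl]propanoate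
Product: 8 tert-butyl 3-[(2R,3R)-3-[(3E)-5-hydroxy-3-methylpent-3-en-1-yl]-2-methyloxiran-2-yl]propanoate
Conditions: K2CO3, MeOH, 0 °C → rt
Reagents that add atoms: none
Why: Base-catalysed methanolysis removes the benzoate; the tert-butyl ester and the trisubstituted epoxide are inert to carbonate in methanol.

Step 6
Reactants: 8 tert-butyl 3-[(2R,3R)-3-[(3E)-5-hydroxy-3-methylpent-3-en-1-yl]-2-methyloxiran-2-yl]propanoate
Product: 9 tert-butyl 3-[(2R,3R)-2-methyl-3-[(3E)-3-methyl-5-oxopent-3-en-1-yl]oxiran-2-yl]propanoate
Conditions: activated MnO2, CH2Cl2, rt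
Reagents that add atoms: none
Why: MnO2 oxidises allylic alcohols selectively to enals without over-oxidation and with retention of the E geometry.

Step 7
Reactants: 10 3-bromofuran; 11 oxetane
Product: 13 3-(furan-3-yl)propan-1-ol, via 3-furyllithium 12 (not isolated)
Conditions: n-BuLi, THF, −78 °C; then oxetane, BF3·OEt2, −78 °C; aq. NH4Cl
Reagents that add atoms: none
Why: Bromine–lithium exchange gives 3-furyllithium, which is configurationally and positionally stable at −78 °C; BF3-promoted ring opening of oxetane by the organolithium adds the three-carbon alcohol chain (C5–C7).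

Step 8
Reactants: 13 3-(furan-3-yl)propan-1-ol
Product: 14 3-(furan-3-yl)propyl N,N-diisopropylcarbamate
Conditions: i-Pr2NCOCl, Et3N, CH2Cl2, reflux
Reagents that add atoms: N,N-diisopropylcarbamoyl chloride, CC(C)N(C(C)C)C(Cl)=O
Why: O-Carbamoylation of a primary alcohol; the carbamate is both the directing group for α-lithiation and the leaving group for the later 1,2-shift.

Step 9
Reactants: 14 3-(furan-3-yl)propyl N,N-diisopropylcarbamate; 15 2-isopropenyl-4,4,5,5-tetramethyl-1,3,2-dioxaborolane
Product: 18 2-[(3R)-5-(furan-3-yl)-2-methylpent-1-en-3-yl]-4,4,5,5-tetramethyl-1,3,2-dioxaborolane, via (S)-α-lithiated carbamate 16 (not isolated), via boronate ate complex 17 (not isolated)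
Conditions: s-BuLi, (−)-sparteine, Et2O, −78 °C, 5 h; 15, −78 °C, 1 h; MgBr2·OEt2, then reflux
Reagents that add atoms: none
Why: Hoppe-type sparteine-mediated deprotonation removes the pro-S proton to give the (S)-organolithium, which is borylated with retention. The lithiation–borylation 1,2-metallate rearrangement then moves the isopropenyl group from boron to carbon anti to the departing carbamate (inversion), which should give the (R)-configured C7–B stereocentre.

Step 10
Reactants: 18 2-[(3R)-5-(furan-3-yl)-2-methylpent-1-en-3-yl]-4,4,5,5-tetramethyl-1,3,2-dioxaborolane; 9 tert-butyl 3-[(2R,3R)-2-methyl-3-[(3E)-3-methyl-5-oxopent-3-en-1-yl]oxiran-2-yl]propanoate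
Product: 21 tert-butyl 3-[(2R,3R)-3-[(3E,5S,7E)-10-(furan-3-yl)-5-hydroxy-3,7-dimethyldeca-3,7-dien-1-yl]-2-methyloxiran-2-yl]propanoate, via butyl ate complex 19 (not isolated), via allyl borinic ester 20 (not isolated)
Conditions: 18, n-BuLi (1.0 equiv), THF, −78 °C; TFAA, −78 °C; then 9, −78 °C → rt; aq. NaHCO3/triethanolamine work-up (no peroxide)
Reagents that add atoms: none
Why: n-BuLi adds to the boron of 18 (ate complex 19) and TFAA acylates one pinacol oxygen, which opens the dioxaborolane to the much more reactive and less hindered borinic ester 20. Aldehyde 9 then binds to boron and the allyl group is transferred through a closed six-membered chair (B–O–C10–C9–C8–C7), an SE2′ process in which C9 bonds to C10 while the C7–B bond is traded for the C7=C8 alkene; the closest known reaction type is the allylboration of aldehydes with α-substituted β-methallyl boron reagents through borinic esters made in situ, which is E-selective for trisubstituted alkenes. No ring is closed; the cyclic array exists only in the transition state. C10 is set by 1,3-chirality transfer from C7: with the C6 chain pseudo-equatorial and the enal substituent (C11) equatorial, the (R)-boronate delivers C9 to the aldehyde face that gives 10S. The same equatorial placement of the C6 chain makes C7=C8 E, whereas the axial chair would give the Z alkene together with 10R, so alkene geometry and C10 configuration are coupled and rest on one selectivity. That selectivity is secured by the borinic ester, because the pinacol methyls that push the α-substituent axial in the parent boronic ester no longer crowd the equatorial position, while the axial position meets the B-butyl group. The closed transition state gives 1,2- and not 1,4-addition to the enal, the neutral conditions at −78 °C leave the epoxide, the tert-butyl ester and the furan untouched, and the remote C15/C16 centres have no say, so the step is controlled by the boronate alone.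

Step 11
Reactants: 21 tert-butyl 3-[(2R,3R)-3-[(3E,5S,7E)-10-(furan-3-yl)-5-hydroxy-3,7-dimethyldeca-3,7-dien-1-yl]-2-methyloxiran-2-yl]propanoate
Product: 22 tert-butyl 3-[(2R,3R)-3-[(3E,5S,7E)-5-(acetyloxy)-10-(furan-3-yl)-3,7-dimethyldeca-3,7-dien-1-yl]-2-methyloxiran-2-yl]propanoate
Conditions: Ac2O, pyridine, DMAP (cat.), CH2Cl2, 0 °C
Reagents that add atoms: acetic anhydride, CC(=O)OC(C)=O
Why: DMAP-catalysed acylation of the only free hydroxyl; the epoxide, the tert-butyl ester and the furan are inert, and C10 is not touched.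

Step 12
Reactants: 22 tert-butyl 3-[(2R,3R)-3-[(3E,5S,7E)-5-(acetyloxy)-10-(furan-3-yl)-3,7-dimethyldeca-3,7-dien-1-yl]-2-methyloxiran-2-yl]propanoate
Product: 24 10-acetylirciformonin B [(1R,4E,6S,8E)-11-(furan-3-yl)-1-hydroxy-4,8-dimethyl-1-[(2S)-2-methyl-5-oxooxolan-2-yl]undeca-4,8-dien-6-yl acetate], via O-tert-butyl lactonium ion 23 (not isolated)
Conditions: CSA (0.2 equiv), CH2Cl2, 0 °C → rt
Reagents that add atoms: none
Why: Acid-catalysed epoxide-opening lactonisation: the ester carbonyl oxygen attacks the protonated epoxide 5-exo at the tertiary C16 with inversion, and the resulting lactonium ion loses isobutene. The (15R,16R) epoxide thus becomes the (15R,16S) hydroxy lactone, with the C15–O bond never broken.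

## Compound list

1 | geranyl benzoate, (2E)-3,7-dimethylocta-2,6-dien-1-yl benzoate | CC(C)=CCC/C(C)=C/COC(=O)c1ccccc1 | starting material
2 | (2E,6E)-8-hydroxy-3,7-dimethylocta-2,6-dien-1-yl benzoate | OC/C(C)=C/CC/C(C)=C/COC(=O)c1ccccc1 | intermediate
3 | (2E,6E)-8-bromo-3,7-dimethylocta-2,6-dien-1-yl benzoate | BrC/C(C)=C/CC/C(C)=C/COC(=O)c1ccccc1 | intermediate
4 | tert-butyl acetate | CC(=O)OC(C)(C)C | starting material
5 | lithium enolate of tert-butyl acetate | C=C(O[Li])OC(C)(C)C | intermediate (not isolated)
6 | tert-butyl (4E,8E)-10-(benzoyloxy)-4,8-dimethyldeca-4,8-dienoate | CC(C)(C)OC(=O)CC/C(C)=C/CC/C(C)=C/COC(=O)c1ccccc1 | intermediate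
7 | tert-butyl 3-[(2R,3R)-3-[(3E)-5-(benzoyloxy)-3-methylpent-3-en-1-yl]-2-methyloxiran-2-yl]propanoate | CC(C)(C)OC(=O)CC[C@@]1(C)O[C@@H]1CC/C(C)=C/COC(=O)c1ccccc1 | intermediate
8 | tert-butyl 3-[(2R,3R)-3-[(3E)-5-hydroxy-3-methylpent-3-en-1-yl]-2-methyloxiran-2-yl]propanoate | CC(C)(C)OC(=O)CC[C@@]1(C)O[C@@H]1CC/C(C)=C/CO | intermediate
9 | tert-butyl 3-[(2R,3R)-2-methyl-3-[(3E)-3-methyl-5-oxopent-3-en-1-yl]oxiran-2-yl]propanoate | CC(C)(C)OC(=O)CC[C@@]1(C)O[C@@H]1CC/C(C)=C/C=O | intermediate
10 | 3-bromofuran | Brc1ccoc1 | starting material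
11 | oxetane | C1COC1 | starting material
12 | 3-furyllithium | [Li]c1ccoc1 | intermediate (not isolated)
13 | 3-(furan-3-yl)propan-1-ol | OCCCc1ccoc1 | intermediate
14 | 3-(furan-3-yl)propyl N,N-diisopropylcarbamate | CC(C)N(C(C)C)C(=O)OCCCc1ccoc1 | intermediate
15 | 2-isopropenyl-4,4,5,5-tetramethyl-1,3,2-dioxaborolane | CC(=C)B1OC(C)(C)C(C)(C)O1 | starting material
16 | (1S)-3-(furan-3-yl)-1-lithiopropyl N,N-diisopropylcarbamate (as its (−)-sparteine complex) | [Li][C@@H](CCc1ccoc1)OC(=O)N(C(C)C)C(C)C | intermediate (not isolated)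
17 | lithium [(1S)-1-(diisopropylcarbamoyloxy)-3-(furan-3-yl)propyl](isopropenyl)(pinacolato)borate | [Li+].CC(=C)[B-]1(OC(C)(C)C(C)(C)O1)[C@@H](CCc1ccoc1)OC(=O)N(C(C)C)C(C)C | intermediate (not isolated)
18 | 2-[(3R)-5-(furan-3-yl)-2-methylpent-1-en-3-yl]-4,4,5,5-tetramethyl-1,3,2-dioxaborolane | CC(=C)[C@@H](CCc1ccoc1)B1OC(C)(C)C(C)(C)O1 | intermediate
19 | lithium butyl[(3R)-5-(furan-3-yl)-2-methylpent-1-en-3-yl](pinacolato)borate | CC(=C)[C@@H](CCc1ccoc1)[B-]1(CCCC)OC(C)(C)C(C)(C)O1.[Li+] | intermediate (not isolated)
20 | 3-({butyl[(3R)-5-(furan-3-yl)-2-methylpent-1-en-3-yl]boranyl}oxy)-2,3-dimethylbutan-2-yl trifluoroacetate | CC(=C)[C@@H](CCc1ccoc1)B(CCCC)OC(C)(C)C(C)(C)OC(=O)C(F)(F)F | intermediate (not isolated)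
21 | tert-butyl 3-[(2R,3R)-3-[(3E,5S,7E)-10-(furan-3-yl)-5-hydroxy-3,7-dimethyldeca-3,7-dien-1-yl]-2-methyloxiran-2-yl]propanoate | CC(C)(C)OC(=O)CC[C@@]1(C)O[C@@H]1CC/C(C)=C/[C@@H](O)C/C(C)=C/CCc1ccoc1 | intermediate
22 | tert-butyl 3-[(2R,3R)-3-[(3E,5S,7E)-5-(acetyloxy)-10-(furan-3-yl)-3,7-dimethyldeca-3,7-dien-1-yl]-2-methyloxiran-2-yl]propanoate | CC(C)(C)OC(=O)CC[C@@]1(C)O[C@@H]1CC/C(C)=C/[C@@H](OC(C)=O)C/C(C)=C/CCc1ccoc1 | intermediate
23 | (5S)-5-[(1R,4E,6S,8E)-6-(acetyloxy)-11-(furan-3-yl)-1-hydroxy-4,8-dimethylundeca-4,8-dien-1-yl]-2-tert-butoxy-5-methyl-4,5-dihydro-3H-furan-1-ium | CC(=O)O[C@H](/C=C(\C)CC[C@@H](O)[C@]1(C)CCC(OC(C)(C)C)=[O+]1)C/C(C)=C/CCc1ccoc1 | intermediate (not isolated)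
24 | 10-acetylirciformonin B, (1R,4E,6S,8E)-11-(furan-3-yl)-1-hydroxy-4,8-dimethyl-1-[(2S)-2-methyl-5-oxooxolan-2-yl]undeca-4,8-dien-6-yl acetate | CC(=O)O[C@H](/C=C(\C)CC[C@@H](O)[C@]1(C)CCC(=O)O1)C/C(C)=C/CCc1ccoc1 | target

## Step count and least certain steps

Total: 12 steps. Longest linear sequence: 9 steps (steps 1–6, then 10–12). The boronate branch (steps 7–9) is 3 steps.

**Step 10 (key step).** The likely failures are leakage through the axial chair, which would give the Z-C7=C8 alkene together with the 10R configuration; a 1,3-borotropic shift of the borinic ester before addition, which would lose the C7 stereocentre and give a branched adduct; and slow addition to the β,β-disubstituted enal. The fallback sets out from 13 and 9 and returns at 21. Alcohol 13 is oxidised (SO3·pyridine, DMSO) to 3-(furan-3-yl)propanal F1, which is olefinated with Ph3P=C(CH3)CO2Et to ethyl (2E)-5-(furan-3-yl)-2-methylpent-2-enoate F2, so that the E geometry of C7=C8 is fixed in advance. DIBAL reduction gives (2E)-5-(furan-3-yl)-2-methylpent-2-en-1-ol F3, and Corey–Kim chlorination (NCS, Me2S) gives 3-[(3E)-5-chloro-4-methylpent-3-en-1-yl]furan F4. The allylbarium reagent from F4 (reactive barium, THF, −78 °C) adds to 9 at its α-carbon with retention of alkene geometry and should give 21 mixed with its C10 epimer F5. Oxidation of the mixture (Dess–Martin periodinane, NaHCO3) gives the dienone tert-butyl 3-[(2R,3R)-3-[(3E,7E)-10-(furan-3-yl)-3,7-dimethyl-5-oxodeca-3,7-dien-1-yl]-2-methyloxiran-2-yl]propanoate F6. Corey–Bakshi–Shibata reduction with the (R)-oxazaborolidine (alkenyl as the large group) should then give 21.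

**Step 9.** During the slow carbamate deprotonation, s-BuLi may also metalate the furan at C2/C5, and the 1,2-migration of the pinacol ate complex may be incomplete. The fallback sets out from 13 and returns at 18. The allylic alcohol F3 (made from 13 as in the fallback for step 10) is converted with methyl chloroformate and pyridine to (2E)-5-(furan-3-yl)-2-methylpent-2-en-1-yl methyl carbonate F7. A copper(I)-catalysed enantioselective γ-selective allylic borylation (CuCl, chiral bisphosphine, B2pin2, KOt-Bu) then places boron at C7 and moves the alkene to C8=C9 to give 18. The ligand enantiomer would be chosen to give the R configuration, and no organolithium is involved.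

**Step 12.** The acid may ionise the allylic acetate (allylic transposition or elimination), degrade the furan, open the epoxide 6-endo or with partial SN1 character at C16, or start a cation–olefin cyclisation onto C11=C12. The fallback sets out from 9 and returns at 24. The lactone is closed before the union, when neither furan nor allylic acetate is present. CSA converts 9 to (2E,6R)-6-hydroxy-3-methyl-6-[(2S)-2-methyl-5-oxooxolan-2-yl]hex-2-enal F8. TESOTf and 2,6-lutidine give the silyl ether (2E,6R)-3-methyl-6-[(2S)-2-methyl-5-oxooxolan-2-yl]-6-[(triethylsilyl)oxy]hex-2-enal F9. Allylboration with 18 under the conditions of step 10 gives (5S)-5-[(1R,4E,6S,8E)-11-(furan-3-yl)-6-hydroxy-4,8-dimethyl-1-[(triethylsilyl)oxy]undeca-4,8-dien-1-yl]-5-methyloxolan-2-one F10. Acetylation gives (1R,4E,6S,8E)-11-(furan-3-yl)-4,8-dimethyl-1-[(2S)-2-methyl-5-oxooxolan-2-yl]-1-[(triethylsilyl)oxy]undeca-4,8-dien-6-yl acetate F11, and HF·pyridine in THF/pyridine gives 24.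

**Step 4.** Site selectivity between C15=C16 and C11=C12 may be incomplete, the facial selectivity may be insufficient, and the ketone catalyst may be lost by Baeyer–Villiger oxidation. The fallback sets out from 2 and returns at 7. Sharpless asymmetric epoxidation of the allylic alcohol 2 (Ti(Oi-Pr)4, D-(−)-diethyl tartrate, t-BuOOH, 4 Å sieves, −20 °C) acts only on the alkene that carries the free hydroxymethyl group. By the empirical rule for E-2-methylallylic alcohols it should give (2E)-5-[(2R,3R)-3-(hydroxymethyl)-3-methyloxiran-2-yl]-3-methylpent-2-en-1-yl benzoate F12. Oxidation (SO3·pyridine, DMSO) gives (2E)-5-[(2R,3S)-3-formyl-3-methyloxiran-2-yl]-3-methylpent-2-en-1-yl benzoate F13. Wittig reaction with Ph3P=CHCO2t-Bu gives tert-butyl (2E)-3-[(2R,3R)-3-[(3E)-5-(benzoyloxy)-3-methylpent-3-en-1-yl]-2-methyloxiran-2-yl]prop-2-enoate F14. Diimide (2-nitrobenzenesulfonylhydrazide, Et3N) reduces only the disubstituted conjugated alkene and gives 7.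

## Further compounds

F1 | step 10 | 3-(furan-3-yl)propanal | O=CCCc1ccoc1
F2 | step 10 | ethyl (2E)-5-(furan-3-yl)-2-methylpent-2-enoate | CCOC(=O)/C(C)=C/CCc1ccoc1
F3 | step 10 | (2E)-5-(furan-3-yl)-2-methylpent-2-en-1-ol | OC/C(C)=C/CCc1ccoc1
F4 | step 10 | 3-[(3E)-5-chloro-4-methylpent-3-en-1-yl]furan | ClC/C(C)=C/CCc1ccoc1
F5 | step 10 | tert-butyl 3-[(2R,3R)-3-[(3E,5R,7E)-10-(furan-3-yl)-5-hydroxy-3,7-dimethyldeca-3,7-dien-1-yl]-2-methyloxiran-2-yl]propanoate (C10 epimer of 21) | CC(C)(C)OC(=O)CC[C@@]1(C)O[C@@H]1CC/C(C)=C/[C@H](O)C/C(C)=C/CCc1ccoc1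
F6 | step 10 | tert-butyl 3-[(2R,3R)-3-[(3E,7E)-10-(furan-3-yl)-3,7-dimethyl-5-oxodeca-3,7-dien-1-yl]-2-methyloxiran-2-yl]propanoate | CC(C)(C)OC(=O)CC[C@@]1(C)O[C@@H]1CC/C(C)=C/C(=O)C/C(C)=C/CCc1ccoc1
F7 | step 9 | (2E)-5-(furan-3-yl)-2-methylpent-2-en-1-yl methyl carbonate | COC(=O)OC/C(C)=C/CCc1ccoc1
F8 | step 12 | (2E,6R)-6-hydroxy-3-methyl-6-[(2S)-2-methyl-5-oxooxolan-2-yl]hex-2-enal | O=C/C=C(\C)CC[C@@H](O)[C@]1(C)CCC(=O)O1
F9 | step 12 | (2E,6R)-3-methyl-6-[(2S)-2-methyl-5-oxooxolan-2-yl]-6-[(triethylsilyl)oxy]hex-2-enal | O=C/C=C(\C)CC[C@@H](O[Si](CC)(CC)CC)[C@]1(C)CCC(=O)O1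
F10 | step 12 | (5S)-5-[(1R,4E,6S,8E)-11-(furan-3-yl)-6-hydroxy-4,8-dimethyl-1-[(triethylsilyl)oxy]undeca-4,8-dien-1-yl]-5-methyloxolan-2-one | O[C@H](/C=C(\C)CC[C@@H](O[Si](CC)(CC)CC)[C@]1(C)CCC(=O)O1)C/C(C)=C/CCc1ccoc1
F11 | step 12 | (1R,4E,6S,8E)-11-(furan-3-yl)-4,8-dimethyl-1-[(2S)-2-methyl-5-oxooxolan-2-yl]-1-[(triethylsilyl)oxy]undeca-4,8-dien-6-yl acetate | CC(=O)O[C@H](/C=C(\C)CC[C@@H](O[Si](CC)(CC)CC)[C@]1(C)CCC(=O)O1)C/C(C)=C/CCc1ccoc1
F12 | step 4 | (2E)-5-[(2R,3R)-3-(hydroxymethyl)-3-methyloxiran-2-yl]-3-methylpent-2-en-1-yl benzoate | OC[C@@]1(C)O[C@@H]1CC/C(C)=C/COC(=O)c1ccccc1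
F13 | step 4 | (2E)-5-[(2R,3S)-3-formyl-3-methyloxiran-2-yl]-3-methylpent-2-en-1-yl benzoate | O=C[C@@]1(C)O[C@@H]1CC/C(C)=C/COC(=O)c1ccccc1
F14 | step 4 | tert-butyl (2E)-3-[(2R,3R)-3-[(3E)-5-(benzoyloxy)-3-methylpent-3-en-1-yl]-2-methyloxiran-2-yl]prop-2-enoate | CC(C)(C)OC(=O)/C=C/[C@@]1(C)O[C@@H]1CC/C(C)=C/COC(=O)c1ccccc1
A1 | alternative 1 | tert-butyl 3-[(2R,3R)-3-[(3E)-4-iodo-3-methylbut-3-en-1-yl]-2-methyloxiran-2-yl]propanoate | CC(C)(C)OC(=O)CC[C@@]1(C)O[C@@H]1CC/C(C)=C/I
A2 | alternative 1 | (3E)-6-(furan-3-yl)-3-methylhex-3-enal | O=CC/C(C)=C/CCc1ccoc1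
A3 | alternative 2 | tert-butyl 3-[(2R,3R)-3-[(3E)-5-{[(3R)-5-(furan-3-yl)-2-methylpent-1-en-3-yl]oxy}-3-methylpent-3-en-1-yl]-2-methyloxiran-2-yl]propanoate | CC(C)(C)OC(=O)CC[C@@]1(C)O[C@@H]1CC/C(C)=C/CO[C@H](CCc1ccoc1)C(C)=C
A4 | alternative 3 | (4E,6S,8E)-11-(furan-3-yl)-4,8-dimethyl-1-oxoundeca-4,8-dien-6-yl acetate | CC(=O)O[C@H](/C=C(\C)CCC=O)C/C(C)=C/CCc1ccoc1
A5 | alternative 3 | 5-methyl-2-(trimethylsilyloxy)furan | Cc1ccc(O[Si](C)(C)C)o1
A6 | alternative 3 | (1R,4E,6S,8E)-11-(furan-3-yl)-1-hydroxy-4,8-dimethyl-1-[(2S)-2-methyl-5-oxo-2,5-dihydrofuran-2-yl]undeca-4,8-dien-6-yl acetate | CC(=O)O[C@H](/C=C(\C)CC[C@@H](O)[C@]1(C)C=CC(=O)O1)C/C(C)=C/CCc1ccoc1
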